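**Plan**
1. Retrosynthesis: the C11=C12 and C11'=C12' double bonds are cut first (two Wittig reactions), giving C10 dialdehyde 31 and two C15 phosphonium salts, 17 (oxabicyclic end) and 30 (triol end).
2. In 17 the 7-oxabicyclo[2.2.1]heptane is cut at C1–C2 and O–C3. The gem-dimethyl carbon C1 lies next to the oxygenated bridgehead C6, and C2–C3 carries the other C–O bond of the bridge, so a C1/C6 epoxide can add its C–O bond across a C2=C3 vinyl group; the precursor is acyclic epoxide 8.
3. Forward, 8 is built from ethyl acetoacetate, acetone and an allyl unit; one Lewis-acid step then closes the carbocycle and the oxygen bridge together, and C7 is extended to the C15 salt.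
4. The triol ring comes from ketoisophorone 18 (all ring carbons present); its C5'–C6' epoxide is opened by water at C6' once the side chain is in place.
5. Stereochemistry: C5 from catalytic asymmetric allylation, C6 from Sharpless epoxidation, C3 from the geometry of the bridge; C3' from asymmetric transfer hydrogenation, C5' from Sharpless epoxidation, C6' by inversion in the hydrolysis.
6. The polyene is joined last (17 + 31, then + 30) and equilibrated to all-E.

Key step: step 7

Remark: ring atoms carry carotenoid numbers (C1 = CMe2, C3 = O-bearing CH, C5 = C(Me)O, C6 = ring carbon bearing the chain; primes for the triol end). The enantiomer of each chiral catalyst is assigned from its accepted model and would be verified on the first chiral intermediate.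

**Oxabicyclic end**

Step 1
Reactants: 1 ethyl acetoacetate; 2 acetone
Product: 3 ethyl 2-acetyl-3-methylbut-2-enoate
Conditions: TiCl4, pyridine, THF, 0 °C to rt
Reagents that add atoms: none
Why: Knoevenagel condensation (Lehnert conditions) should dehydrate the adduct of the active methylene compound and the ketone to the fully substituted alkylidene acetoacetate, which already holds C1 with both methyls, C6, C7 and C5.

Step 2
Reactants: 3 ethyl 2-acetyl-3-methylbut-2-enoate
Product: 4 ethyl 2-[(2R)-2-hydroxypent-4-en-2-yl]-3-methylbut-2-enoate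
Conditions: allyl-B(Oi-Pr)2, (R)-3,3'-dibromo-BINOL (15 mol%), t-BuOH, PhMe/PhCF3, −35 °C
Reagents that add atoms: allyldiisopropoxyborane, C=CCB(OC(C)C)OC(C)C
Why: Diol-catalysed asymmetric allylboration of a methyl ketone through a closed chair transition state should add allyl to the ketone only and set C5 as the (R)-carbinol, the bulky alkenyl group against methyl providing the facial bias.

Step 3
Reactants: 4 ethyl 2-[(2R)-2-hydroxypent-4-en-2-yl]-3-methylbut-2-enoate
Product: 5 ethyl 3-methyl-2-[(2R)-2-(triethylsilyloxy)pent-4-en-2-yl]but-2-enoate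
Conditions: Et3SiOTf, 2,6-lutidine, CH2Cl2, −78 to 0 °C
Reagents that add atoms: triethylsilyl triflate, CC[Si](CC)(CC)OS(=O)(=O)C(F)(F)F
Why: Silyl triflate silylation of the hindered tertiary allylic alcohol should mask O5 for the hydride, epoxidation and Lewis-acid steps.

Step 4
Reactants: 5 ethyl 3-methyl-2-[(2R)-2-(triethylsilyloxy)pent-4-en-2-yl]but-2-enoate
Product: 6 3-methyl-2-[(2R)-2-(triethylsilyloxy)pent-4-en-2-yl]but-2-en-1-ol
Conditions: i-Bu2AlH, CH2Cl2, −78 to 0 °C
Reagents that add atoms: none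
Why: 1,2-Reduction of the conjugated ester by the aluminium hydride should give the primary allylic alcohol that the epoxidation catalyst needs as its anchor.

Step 5
Reactants: 6 3-methyl-2-[(2R)-2-(triethylsilyloxy)pent-4-en-2-yl]but-2-en-1-ol
Product: 7 {(2S)-3,3-dimethyl-2-[(2R)-2-(triethylsilyloxy)pent-4-en-2-yl]oxiran-2-yl}methanol
Conditions: Ti(Oi-Pr)4, L-(+)-diethyl tartrate, t-BuOOH, 4 Å molecular sieves, CH2Cl2, −20 °C
Reagents that add atoms: tert-butyl hydroperoxide, CC(C)(C)OO
Why: Sharpless asymmetric epoxidation of the primary allylic alcohol (a tetrasubstituted alkene of the cyclogeraniol kind) should deliver oxygen under reagent control to set C6 as the (S)-epoxide carbon and leave the remote vinyl group untouched.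

Step 6
Reactants: 7 {(2S)-3,3-dimethyl-2-[(2R)-2-(triethylsilyloxy)pent-4-en-2-yl]oxiran-2-yl}methanol
Product: 8 tert-butyl({(2S)-3,3-dimethyl-2-[(2R)-2-(triethylsilyloxy)pent-4-en-2-yl]oxiran-2-yl}methoxy)diphenylsilane
Conditions: t-BuPh2SiCl, imidazole, CH2Cl2, rt
Reagents that add atoms: tert-butyl(chloro)diphenylsilane, CC(C)(C)[Si](Cl)(c1ccccc1)c1ccccc1
Why: Silylation of the primary alcohol removes a free hydroxyl that could bind the Lewis acid or intercept the cation in the next step.

Step 7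
Reactants: 8 tert-butyl({(2S)-3,3-dimethyl-2-[(2R)-2-(triethylsilyloxy)pent-4-en-2-yl]oxiran-2-yl}methoxy)diphenylsilane
Product: 10 tert-butyl{[(1R,2R,4R)-2,6,6-trimethyl-2-(triethylsilyloxy)-7-oxabicyclo[2.2.1]heptan-1-yl]methoxy}diphenylsilane, via tertiary carbocation 9 (not isolated)
Conditions: MeAlCl2, CH2Cl2, −78 to −40 °C; Et3N/MeOH quench
Reagents that add atoms: none
Why: MeAlCl2 binds the epoxide oxygen and the C1–O bond ionises (C6 is flanked by two silyloxy-bearing carbons and has no π donor, so charge builds at the dimethyl-substituted C1) to give tertiary cation 9 with the aluminium alkoxide still on C6; the terminal CH2 of the vinyl group (C2) attacks C1 in the Markovnikov sense and the charge developing at C3 is captured by the C6 alkoxide oxygen, so the epoxide C–O bond adds across the alkene as a formal [3+2] and the Lewis acid is released. The closest known reaction type is the Lewis-acid epoxy-olefin (cation–olefin) cyclisation in which the epoxide oxygen terminates the cyclohexyl cation to give 7-oxabicyclo[2.2.1]heptanes, together with Prins cyclisations of terminal alkenes with internal oxygen capture. The C1–C2 bond closes the carbocycle in a 6-endo-trig mode (the 5-exo alternative would need a primary cation), and the O–C3 bond then closes the oxolane bridge across a boat. C3 is the only new stereocentre and is fixed by C6, because the one-atom oxygen bridge can reach C3 only on the face it occupies at C6; C5 and C6 pass through unchanged (C5–O cis to the bridge) and C1 carries two methyls. The step needs ring closure to outrun 1,2-shift of C5 or C7 to C1 (semipinacol) and proton loss from a C1 methyl; low temperature, the non-basic chloroaluminate, the chair-like six-membered approach of the vinyl group and bulky silyl ethers that keep O5 and O7 away from the cation should secure this.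

Step 8
Reactants: 10 tert-butyl{[(1R,2R,4R)-2,6,6-trimethyl-2-(triethylsilyloxy)-7-oxabicyclo[2.2.1]heptan-1-yl]methoxy}diphenylsilane
Product: 11 (1R,2R,4R)-1-(hydroxymethyl)-2,6,6-trimethyl-7-oxabicyclo[2.2.1]heptan-2-ol
Conditions: Bu4NF, THF, rt to 45 °C
Reagents that add atoms: none
Why: Fluoride-induced desilylation should free both the primary and the tertiary hydroxyl, the bridged ether being inert.

Step 9
Reactants: 11 (1R,2R,4R)-1-(hydroxymethyl)-2,6,6-trimethyl-7-oxabicyclo[2.2.1]heptan-2-ol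
Product: 12 (1S,2R,4R)-2-hydroxy-2,6,6-trimethyl-7-oxabicyclo[2.2.1]heptane-1-carbaldehyde
Conditions: Dess–Martin periodinane, CH2Cl2, rt
Reagents that add atoms: none
Why: Dess–Martin oxidation should convert the neopentyl primary alcohol to the non-enolisable aldehyde and cannot touch the tertiary alcohol.

Step 10
Reactants: 12 (1S,2R,4R)-2-hydroxy-2,6,6-trimethyl-7-oxabicyclo[2.2.1]heptane-1-carbaldehyde; 13 ethyl (2E)-4-(diethoxyphosphoryl)-3-methylbut-2-enoate
Product: 15 ethyl (2E,4E)-5-[(1S,2R,4R)-2-hydroxy-2,6,6-trimethyl-7-oxabicyclo[2.2.1]heptan-1-yl]-3-methylpenta-2,4-dienoate, via lithium phosphonate carbanion 14 (not isolated)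
Conditions: LiCl, DBU, MeCN, 0 °C to rt
Reagents that add atoms: none
Why: Horner–Wadsworth–Emmons olefination under Masamune–Roush conditions should form C7=C8 with E geometry, the weak amine base avoiding an O5 alkoxide and hence retro-aldol opening of the β-hydroxy aldehyde; any 9Z isomer would be removed by chromatography.

Step 11
Reactants: 15 ethyl (2E,4E)-5-[(1S,2R,4R)-2-hydroxy-2,6,6-trimethyl-7-oxabicyclo[2.2.1]heptan-1-yl]-3-methylpenta-2,4-dienoate
Product: 16 (2E,4E)-5-[(1S,2R,4R)-2-hydroxy-2,6,6-trimethyl-7-oxabicyclo[2.2.1]heptan-1-yl]-3-methylpenta-2,4-dien-1-ol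
Conditions: i-Bu2AlH, CH2Cl2, −78 to 0 °C
Reagents that add atoms: none
Why: 1,2-Reduction of the dienoate by the aluminium hydride should give the C15 allylic alcohol without touching the diene.

Step 12
Reactants: 16 (2E,4E)-5-[(1S,2R,4R)-2-hydroxy-2,6,6-trimethyl-7-oxabicyclo[2.2.1]heptan-1-yl]-3-methylpenta-2,4-dien-1-ol
Product: 17 {(2E,4E)-5-[(1S,2R,4R)-2-hydroxy-2,6,6-trimethyl-7-oxabicyclo[2.2.1]heptan-1-yl]-3-methylpenta-2,4-dien-1-yl}triphenylphosphonium bromide
Conditions: Ph3P·HBr, MeOH, 0 °C to rt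
Reagents that add atoms: triphenylphosphine hydrobromide, c1ccccc1[PH+](c1ccccc1)c1ccccc1.[Br-]
Why: Phosphonium salt formation from an allylic alcohol (the standard C15 end-group activation) should proceed by ionisation of the primary allylic alcohol and capture of the unhindered terminus by triphenylphosphine, the bridged ether and the tertiary alcohol being stable to this mild acid.

**Triol end**

Step 13
Reactants: 18 ketoisophorone (2,6,6-trimethylcyclohex-2-ene-1,4-dione)
Product: 19 (4R)-4-hydroxy-2,6,6-trimethylcyclohex-2-en-1-one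
Conditions: RuCl[(R,R)-TsDPEN](p-cymene) (cat.), HCO2H–Et3N, rt
Reagents that add atoms: none
Why: Noyori asymmetric transfer hydrogenation should reduce only the unhindered C4 carbonyl (the other is shielded by the quaternary carbon) and set C3' by the catalyst-controlled hydride transfer to one face of the enone carbonyl.

Step 14
Reactants: 19 (4R)-4-hydroxy-2,6,6-trimethylcyclohex-2-en-1-one
Product: 20 (1R)-3,5,5-trimethyl-4-oxocyclohex-2-en-1-yl 2,2-dimethylpropanoate
Conditions: t-BuCOCl, pyridine, DMAP (cat.), CH2Cl2, 0 °C to rt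
Reagents that add atoms: pivaloyl chloride, CC(C)(C)C(Cl)=O
Why: Acylation gives a pivalate that has no α-hydrogen, keeps O3' from attacking C6' later and is removed by the hydride of step 21.

Step 15
Reactants: 20 (1R)-3,5,5-trimethyl-4-oxocyclohex-2-en-1-yl 2,2-dimethylpropanoate
Product: 22 (1S)-3,5,5-trimethyl-4-{[(trifluoromethyl)sulfonyl]oxy}cyclohex-3-en-1-yl 2,2-dimethylpropanoate, via lithium enolate 21 (not isolated)
Conditions: LiBH(s-Bu)3, THF, −78 °C; then PhNTf2, −78 °C to rt
Reagents that add atoms: N-phenylbis(trifluoromethanesulfonimide), O=S(=O)(N(c1ccccc1)S(=O)(=O)C(F)(F)F)C(F)(F)F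
Why: Conjugate reduction with enolate trapping should work because the bulky hydride adds to the unsubstituted β-carbon of the enone (its carbonyl is blocked by the gem-dimethyl group) and the resulting enolate is O-triflated to the tetrasubstituted enol triflate.

Step 16
Reactants: 22 (1S)-3,5,5-trimethyl-4-{[(trifluoromethyl)sulfonyl]oxy}cyclohex-3-en-1-yl 2,2-dimethylpropanoate
Product: 23 (1S)-4-(hydroxymethyl)-3,5,5-trimethylcyclohex-3-en-1-yl 2,2-dimethylpropanoate
Conditions: Bu3SnCH2OH, Pd(PPh3)4 (cat.), LiCl, 1,4-dioxane, 100 °C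
Reagents that add atoms: (tributylstannyl)methanol, CCCC[Sn](CCCC)(CCCC)CO
Why: Stille (Kosugi) hydroxymethylation should install C7' through oxidative addition of the enol triflate to zerovalent palladium, transmetalation and reductive elimination.

Step 17
Reactants: 23 (1S)-4-(hydroxymethyl)-3,5,5-trimethylcyclohex-3-en-1-yl 2,2-dimethylpropanoate
Product: 24 (1S,4R,6S)-1-(hydroxymethyl)-2,2,6-trimethyl-7-oxabicyclo[4.1.0]heptan-4-yl 2,2-dimethylpropanoate
Conditions: Ti(Oi-Pr)4, L-(+)-diethyl tartrate, t-BuOOH, 4 Å molecular sieves, CH2Cl2, −20 °C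
Reagents that add atoms: tert-butyl hydroperoxide, CC(C)(C)OO
Why: Sharpless asymmetric epoxidation of the cyclohexenylmethanol should place the epoxide under reagent control on the face anti to the C3' ester, which fixes C5' in its final configuration.

Step 18
Reactants: 24 (1S,4R,6S)-1-(hydroxymethyl)-2,2,6-trimethyl-7-oxabicyclo[4.1.0]heptan-4-yl 2,2-dimethylpropanoate
Product: 25 (1R,4R,6S)-1-formyl-2,2,6-trimethyl-7-oxabicyclo[4.1.0]heptan-4-yl 2,2-dimethylpropanoate
Conditions: Pr4N[RuO4] (cat.), N-methylmorpholine N-oxide, 4 Å molecular sieves, CH2Cl2, rt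
Reagents that add atoms: none
Why: Ley–Griffith oxidation is neutral, so the primary alcohol should go to the aldehyde without opening the acid-sensitive epoxide.

Step 19
Reactants: 25 (1R,4R,6S)-1-formyl-2,2,6-trimethyl-7-oxabicyclo[4.1.0]heptan-4-yl 2,2-dimethylpropanoate; 13 ethyl (2E)-4-(diethoxyphosphoryl)-3-methylbut-2-enoate
Product: 27 ethyl (2E,4E)-5-[(1R,4R,6S)-4-(2,2-dimethylpropanoyloxy)-2,2,6-trimethyl-7-oxabicyclo[4.1.0]heptan-1-yl]-3-methylpenta-2,4-dienoate, via sodium phosphonate carbanion 26 (not isolated)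
Conditions: NaH, THF, 0 °C; then 25, 0 °C to rt
Reagents that add atoms: none
Why: Horner–Wadsworth–Emmons olefination with the preformed sodium carbanion, which is more reactive toward the hindered aldehyde than an amine-generated one and is acceptable here because 25 has no free hydroxyl and no enolisable position, should give the E C7'=C8' bond and the C15 epoxy dienoate, the classical precursor of 5,6-oxygenated carotenoid end groups; the hindered pivalate and the epoxide are inert to the stabilised carbanion.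

Step 20
Reactants: 27 ethyl (2E,4E)-5-[(1R,4R,6S)-4-(2,2-dimethylpropanoyloxy)-2,2,6-trimethyl-7-oxabicyclo[4.1.0]heptan-1-yl]-3-methylpenta-2,4-dienoate
Product: 28 ethyl (2E,4E)-5-[(1S,2S,4R)-4-(2,2-dimethylpropanoyloxy)-1,2-dihydroxy-2,6,6-trimethylcyclohexyl]-3-methylpenta-2,4-dienoate
Conditions: HClO4 (cat.), THF–H2O, 0 °C
Reagents that add atoms: water, O
Why: Acid-catalysed epoxide hydrolysis should occur by attack of water on the allylic C6' anti to the protonated oxygen (trans-diaxial opening with inversion), giving the 5',6'-trans diol with O6' cis to O3'; the dienoate acceptor disfavours a free C6' cation and furanoid closure, and the pivalate keeps O3' from closing a bridge.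

Step 21
Reactants: 28 ethyl (2E,4E)-5-[(1S,2S,4R)-4-(2,2-dimethylpropanoyloxy)-1,2-dihydroxy-2,6,6-trimethylcyclohexyl]-3-methylpenta-2,4-dienoate
Product: 29 (1S,2S,4R)-1-[(1E,3E)-5-hydroxy-3-methylpenta-1,3-dien-1-yl]-2,6,6-trimethylcyclohexane-1,2,4-triol
Conditions: i-Bu2AlH (excess), CH2Cl2/THF, −78 to 0 °C
Reagents that add atoms: none
Why: Hydride reduction should convert the dienoate to the allylic alcohol and cleave the pivalate reductively in the same operation.

Step 22
Reactants: 29 (1S,2S,4R)-1-[(1E,3E)-5-hydroxy-3-methylpenta-1,3-dien-1-yl]-2,6,6-trimethylcyclohexane-1,2,4-triol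
Product: 30 {(2E,4E)-3-methyl-5-[(1S,2S,4R)-1,2,4-trihydroxy-2,6,6-trimethylcyclohexyl]penta-2,4-dien-1-yl}triphenylphosphonium bromide
Conditions: Ph3P·HBr, MeOH, 0 °C to rt
Reagents that add atoms: triphenylphosphine hydrobromide, c1ccccc1[PH+](c1ccccc1)c1ccccc1.[Br-]
Why: Phosphonium salt formation should take place selectively at the primary allylic alcohol, phosphine capture at the unhindered terminus being faster than any reaction at the secondary or tertiary hydroxyls.

**Assembly**

Step 23
Reactants: 17 oxabicyclic C15 phosphonium bromide; 31 (2E,4E,6E)-2,7-dimethylocta-2,4,6-trienedial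
Product: 33 (2E,4E,6E,8E,10E,12E)-13-[(1S,2R,4R)-2-hydroxy-2,6,6-trimethyl-7-oxabicyclo[2.2.1]heptan-1-yl]-2,7,11-trimethyltrideca-2,4,6,8,10,12-hexaenal, via phosphorus ylide 32 (not isolated)
Conditions: NaOMe, CH2Cl2–MeOH, 0 °C to rt, 31 in excess; brief reflux in EtOH
Reagents that add atoms: none
Why: Wittig olefination of one formyl group of the excess dialdehyde should form C11=C12 and give the C25 aldehyde, any Z isomer at the new bond being equilibrated thermally to E.

Step 24
Reactants: 33 C25 aldehyde; 30 triol C15 phosphonium bromide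
Product: 35 target CNP0261804.1, via phosphorus ylide 34 (not isolated)
Conditions: NaOMe, CH2Cl2–MeOH, 0 °C to rt; then reflux in EtOH in the dark
Reagents that add atoms: none
Why: The second Wittig olefination should form C11'=C12' in the presence of the free hydroxyls (the ylide is formed reversibly by methoxide), and thermal equilibration should converge the polyene on the all-E target.

**Compound list**
1 | ethyl acetoacetate | CCOC(=O)CC(C)=O | starting material
2 | acetone | CC(C)=O | starting material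
3 | ethyl 2-acetyl-3-methylbut-2-enoate | CCOC(=O)C(C(C)=O)=C(C)C | intermediate
4 | ethyl 2-[(2R)-2-hydroxypent-4-en-2-yl]-3-methylbut-2-enoate | CCOC(=O)C(=C(C)C)[C@](C)(O)CC=C | intermediate
5 | ethyl 3-methyl-2-[(2R)-2-(triethylsilyloxy)pent-4-en-2-yl]but-2-enoate | CCOC(=O)C(=C(C)C)[C@](C)(O[Si](CC)(CC)CC)CC=C | intermediate
6 | 3-methyl-2-[(2R)-2-(triethylsilyloxy)pent-4-en-2-yl]but-2-en-1-ol | OCC(=C(C)C)[C@](C)(O[Si](CC)(CC)CC)CC=C | intermediate
7 | {(2S)-3,3-dimethyl-2-[(2R)-2-(triethylsilyloxy)pent-4-en-2-yl]oxiran-2-yl}methanol | OC[C@@]1(OC1(C)C)[C@](C)(O[Si](CC)(CC)CC)CC=C | intermediate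
8 | tert-butyl({(2S)-3,3-dimethyl-2-[(2R)-2-(triethylsilyloxy)pent-4-en-2-yl]oxiran-2-yl}methoxy)diphenylsilane | CC(C)(C)[Si](c1ccccc1)(c1ccccc1)OC[C@@]1(OC1(C)C)[C@](C)(O[Si](CC)(CC)CC)CC=C | intermediate
9 | ring-opened tertiary carbocation (C1 cation, methyldichloroaluminate on O6) | C[C+](C)[C@](CO[Si](c1ccccc1)(c1ccccc1)C(C)(C)C)(O[Al-](C)(Cl)Cl)[C@](C)(O[Si](CC)(CC)CC)CC=C | intermediate
10 | tert-butyl{[(1R,2R,4R)-2,6,6-trimethyl-2-(triethylsilyloxy)-7-oxabicyclo[2.2.1]heptan-1-yl]methoxy}diphenylsilane | CC(C)(C)[Si](c1ccccc1)(c1ccccc1)OC[C@]12O[C@H](CC1(C)C)C[C@@]2(C)O[Si](CC)(CC)CC | intermediate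
11 | (1R,2R,4R)-1-(hydroxymethyl)-2,6,6-trimethyl-7-oxabicyclo[2.2.1]heptan-2-ol | OC[C@]12O[C@H](CC1(C)C)C[C@@]2(C)O | intermediate
12 | (1S,2R,4R)-2-hydroxy-2,6,6-trimethyl-7-oxabicyclo[2.2.1]heptane-1-carbaldehyde | O=C[C@]12O[C@H](CC1(C)C)C[C@@]2(C)O | intermediate
13 | ethyl (2E)-4-(diethoxyphosphoryl)-3-methylbut-2-enoate | CCOC(=O)/C=C(C)/CP(=O)(OCC)OCC | starting material
14 | lithium carbanion of 13 | [Li+].CCOC(=O)/C=C(C)/[CH-]P(=O)(OCC)OCC | intermediate
15 | ethyl (2E,4E)-5-[(1S,2R,4R)-2-hydroxy-2,6,6-trimethyl-7-oxabicyclo[2.2.1]heptan-1-yl]-3-methylpenta-2,4-dienoate | CCOC(=O)/C=C(C)/C=C/[C@]12O[C@H](CC1(C)C)C[C@@]2(C)O | intermediate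
16 | (2E,4E)-5-[(1S,2R,4R)-2-hydroxy-2,6,6-trimethyl-7-oxabicyclo[2.2.1]heptan-1-yl]-3-methylpenta-2,4-dien-1-ol | OC/C=C(C)/C=C/[C@]12O[C@H](CC1(C)C)C[C@@]2(C)O | intermediate
17 | {(2E,4E)-5-[(1S,2R,4R)-2-hydroxy-2,6,6-trimethyl-7-oxabicyclo[2.2.1]heptan-1-yl]-3-methylpenta-2,4-dien-1-yl}triphenylphosphonium bromide | c1ccccc1[P+](c1ccccc1)(c1ccccc1)C/C=C(C)/C=C/[C@]12O[C@H](CC1(C)C)C[C@@]2(C)O.[Br-] | intermediate
18 | ketoisophorone (2,6,6-trimethylcyclohex-2-ene-1,4-dione) | CC1=CC(=O)CC(C)(C)C1=O | starting material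
19 | (4R)-4-hydroxy-2,6,6-trimethylcyclohex-2-en-1-one | CC1=C[C@H](O)CC(C)(C)C1=O | intermediate
20 | (1R)-3,5,5-trimethyl-4-oxocyclohex-2-en-1-yl 2,2-dimethylpropanoate | CC1=C[C@H](OC(=O)C(C)(C)C)CC(C)(C)C1=O | intermediate
21 | lithium (4S)-4-(2,2-dimethylpropanoyloxy)-2,6,6-trimethylcyclohex-1-en-1-olate | [Li+].CC1=C([O-])C(C)(C)C[C@@H](OC(=O)C(C)(C)C)C1 | intermediate
22 | (1S)-3,5,5-trimethyl-4-{[(trifluoromethyl)sulfonyl]oxy}cyclohex-3-en-1-yl 2,2-dimethylpropanoate | CC1=C(OS(=O)(=O)C(F)(F)F)C(C)(C)C[C@@H](OC(=O)C(C)(C)C)C1 | intermediate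
23 | (1S)-4-(hydroxymethyl)-3,5,5-trimethylcyclohex-3-en-1-yl 2,2-dimethylpropanoate | CC1=C(CO)C(C)(C)C[C@@H](OC(=O)C(C)(C)C)C1 | intermediate
24 | (1S,4R,6S)-1-(hydroxymethyl)-2,2,6-trimethyl-7-oxabicyclo[4.1.0]heptan-4-yl 2,2-dimethylpropanoate | OC[C@]12O[C@@]1(C)C[C@H](OC(=O)C(C)(C)C)CC2(C)C | intermediate
25 | (1R,4R,6S)-1-formyl-2,2,6-trimethyl-7-oxabicyclo[4.1.0]heptan-4-yl 2,2-dimethylpropanoate | O=C[C@]12O[C@@]1(C)C[C@H](OC(=O)C(C)(C)C)CC2(C)C | intermediate
26 | sodium carbanion of 13 | [Na+].CCOC(=O)/C=C(C)/[CH-]P(=O)(OCC)OCC | intermediate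
27 | ethyl (2E,4E)-5-[(1R,4R,6S)-4-(2,2-dimethylpropanoyloxy)-2,2,6-trimethyl-7-oxabicyclo[4.1.0]heptan-1-yl]-3-methylpenta-2,4-dienoate | CCOC(=O)/C=C(C)/C=C/[C@]12O[C@@]1(C)C[C@H](OC(=O)C(C)(C)C)CC2(C)C | intermediate
28 | ethyl (2E,4E)-5-[(1S,2S,4R)-4-(2,2-dimethylpropanoyloxy)-1,2-dihydroxy-2,6,6-trimethylcyclohexyl]-3-methylpenta-2,4-dienoate | CCOC(=O)/C=C(C)/C=C/[C@]1(O)C(C)(C)C[C@@H](OC(=O)C(C)(C)C)C[C@]1(C)O | intermediate
29 | (1S,2S,4R)-1-[(1E,3E)-5-hydroxy-3-methylpenta-1,3-dien-1-yl]-2,6,6-trimethylcyclohexane-1,2,4-triol | OC/C=C(C)/C=C/[C@]1(O)C(C)(C)C[C@@H](O)C[C@]1(C)O | intermediate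
30 | {(2E,4E)-3-methyl-5-[(1S,2S,4R)-1,2,4-trihydroxy-2,6,6-trimethylcyclohexyl]penta-2,4-dien-1-yl}triphenylphosphonium bromide | c1ccccc1[P+](c1ccccc1)(c1ccccc1)C/C=C(C)/C=C/[C@]1(O)C(C)(C)C[C@@H](O)C[C@]1(C)O.[Br-] | intermediate
31 | (2E,4E,6E)-2,7-dimethylocta-2,4,6-trienedial | O=C/C(C)=C/C=C/C=C(C)/C=O | starting material
32 | phosphorus ylide of 17 | c1ccccc1[P+](c1ccccc1)(c1ccccc1)[CH-]/C=C(C)/C=C/[C@]12O[C@H](CC1(C)C)C[C@@]2(C)O | intermediate
33 | (2E,4E,6E,8E,10E,12E)-13-[(1S,2R,4R)-2-hydroxy-2,6,6-trimethyl-7-oxabicyclo[2.2.1]heptan-1-yl]-2,7,11-trimethyltrideca-2,4,6,8,10,12-hexaenal | O=C/C(C)=C/C=C/C=C(C)/C=C/C=C(C)/C=C/[C@]12O[C@H](CC1(C)C)C[C@@]2(C)O | intermediate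
34 | phosphorus ylide of 30 | c1ccccc1[P+](c1ccccc1)(c1ccccc1)[CH-]/C=C(C)/C=C/[C@]1(O)C(C)(C)C[C@@H](O)C[C@]1(C)O | intermediate
35 | CNP0261804.1 (all-E; oxabicyclic end 3R,5R,6S; triol end 3'R,5'S,6'S) | CC(/C=C/C=C(C)/C=C/[C@]12O[C@H](CC1(C)C)C[C@@]2(C)O)=C\C=C\C=C(C)\C=C\C=C(C)\C=C\[C@]1(O)C(C)(C)C[C@@H](O)C[C@]1(C)O | target

**Step count and risks**
Total steps: 24. Longest linear sequence: 14 (steps 1–12, 23, 24).

Step 7. What may go wrong: 1,2-shift of C5 or C7 to the cationic C1, or loss of a methyl proton, may outrun attack by the weakly nucleophilic vinyl group, and the secondary cation at C3 may be lost by hydride shift before the ether closes. The fallback sets out from 8 and comes back at 10; it replaces the alkene by a far stronger π-nucleophile and closes the bridge separately. Tsuji–Wacker oxidation of the vinyl group (PdCl2 cat., CuCl, O2, DMF–H2O) would give the methyl ketone F1. Kinetic enolisation and silylation (LiN(i-Pr)2, Me3SiCl, THF, −78 °C) would give the terminal trimethylsilyl enol ether F2. TiCl4 in CH2Cl2 at −78 °C would then open the epoxide at C1 and the enol silane would alkylate the tertiary cation (Mukaiyama/Reetz tert-alkylation), forming C1–C2 and the hydroxy ketone F3. PhSH with BF3·OEt2 would convert the C3 carbonyl to a thionium ion that the C6 hydroxyl captures across the ring, giving the bridgehead phenylthio ether F4. Raney Ni in EtOH would replace sulfur by hydrogen to give 10.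

Step 2. What may go wrong: the cross-conjugated keto ester may bind the boronate through both carbonyls and add slowly or with poor facial discrimination. The fallback sets out from 3 and comes back at 7; it gives up control at C5 and lets the epoxidation reagent sort the enantiomers. Barbier allylation (allyl bromide, In powder, THF–H2O) would give the racemic carbinol F5. The conditions of steps 3 and 4 would give the racemic silyl ether F6 and the racemic allylic alcohol F7. Sharpless epoxidation as in step 5 would oxidise both enantiomers on the reagent-dictated face, giving 7 and its C5 epimer F8 as diastereomers that are separated by chromatography.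

Step 20. What may go wrong: partial SN1 opening at the allylic C6' would erode the inversion, and the C5' oxygen could close onto C8' (furanoid rearrangement). The fallback sets out from 23 and comes back at 28; it opens a non-allylic epoxide at C5' instead. Sharpless epoxidation of 23 with D-(−)-diethyl tartrate would give the syn epoxy alcohol F9 (epoxide cis to the pivalate). HClO4 in THF–H2O would open it at C5', the carbon remote from the hydroxymethyl group, with inversion and in the trans-diaxial sense, giving the triol F10 with the same ring configuration as 28. Selective oxidation of the primary alcohol (TEMPO cat., PhI(OAc)2) would give the hydroxy aldehyde F11, and olefination with 13 under the LiCl/DBU conditions of step 10, whose amine base leaves the free hydroxyls undeprotonated, would give 28.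

**Further compounds**
F1 | step 7 | (4R)-4-[(2S)-2-{[tert-butyl(diphenyl)silyl]oxymethyl}-3,3-dimethyloxiran-2-yl]-4-(triethylsilyloxy)pentan-2-one | CC(C)(C)[Si](c1ccccc1)(c1ccccc1)OC[C@@]1(OC1(C)C)[C@](C)(O[Si](CC)(CC)CC)CC(C)=O
F2 | step 7 | trimethylsilyl enol ether of F1 (terminal, 2-silyloxy-1-alkene) | CC(C)(C)[Si](c1ccccc1)(c1ccccc1)OC[C@@]1(OC1(C)C)[C@](C)(O[Si](CC)(CC)CC)CC(=C)O[Si](C)(C)C
F3 | step 7 | (3R,4R)-4-{[tert-butyl(diphenyl)silyl]oxymethyl}-4-hydroxy-3,5,5-trimethyl-3-(triethylsilyloxy)cyclohexan-1-one | CC(C)(C)[Si](c1ccccc1)(c1ccccc1)OC[C@]1(O)C(C)(C)CC(=O)C[C@@]1(C)O[Si](CC)(CC)CC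
F4 | step 7 | tert-butyl{[(1R,2R,4S)-2,6,6-trimethyl-4-(phenylsulfanyl)-2-(triethylsilyloxy)-7-oxabicyclo[2.2.1]heptan-1-yl]methoxy}diphenylsilane | CC(C)(C)[Si](c1ccccc1)(c1ccccc1)OC[C@]12O[C@](Sc3ccccc3)(CC1(C)C)C[C@@]2(C)O[Si](CC)(CC)CC
F5 | step 2 | ethyl 2-(2-hydroxypent-4-en-2-yl)-3-methylbut-2-enoate (racemic) | CCOC(=O)C(=C(C)C)C(C)(O)CC=C
F6 | step 2 | ethyl 3-methyl-2-[2-(triethylsilyloxy)pent-4-en-2-yl]but-2-enoate (racemic) | CCOC(=O)C(=C(C)C)C(C)(O[Si](CC)(CC)CC)CC=C
F7 | step 2 | 3-methyl-2-[2-(triethylsilyloxy)pent-4-en-2-yl]but-2-en-1-ol (racemic) | OCC(=C(C)C)C(C)(O[Si](CC)(CC)CC)CC=C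
F8 | step 2 | {(2S)-3,3-dimethyl-2-[(2S)-2-(triethylsilyloxy)pent-4-en-2-yl]oxiran-2-yl}methanol | OC[C@@]1(OC1(C)C)[C@@](C)(O[Si](CC)(CC)CC)CC=C
F9 | step 20 | (1R,4R,6R)-1-(hydroxymethyl)-2,2,6-trimethyl-7-oxabicyclo[4.1.0]heptan-4-yl 2,2-dimethylpropanoate | OC[C@@]12O[C@]1(C)C[C@H](OC(=O)C(C)(C)C)CC2(C)C
F10 | step 20 | (1R,3S,4R)-3,4-dihydroxy-4-(hydroxymethyl)-3,5,5-trimethylcyclohexyl 2,2-dimethylpropanoate | OC[C@]1(O)C(C)(C)C[C@@H](OC(=O)C(C)(C)C)C[C@]1(C)O
F11 | step 20 | (1R,3S,4S)-4-formyl-3,4-dihydroxy-3,5,5-trimethylcyclohexyl 2,2-dimethylpropanoate | O=C[C@]1(O)C(C)(C)C[C@@H](OC(=O)C(C)(C)C)C[C@]1(C)O
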